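**Plan**
1. Retrosynthesis: the C3–C1′ bond (pyridine to dienyl) is cut first (Suzuki–Miyaura). The C7 ketone is then traced back to an exocyclic C7=CH2 group. Finally C7–C7a and C5–C6 are cut together, which opens the carbocycle to a 3-boryl-4-(methoxalyl)pyridine and 3-methoxybuta-1,2-diene.
2. Enabling feature: in the cyclopenta[c]pyridine core, C7(=O)–C6–C5(OH) is an aldol array bridging the adjacent pyridine carbons C7a and C4a. C7a (a pyridine β-carbon) can carry a metal next to the electrophilic α-keto ester carbon C5, and C7–C6 is a masked methoxy(methyl)ketene, so the five-membered ring is a polarity-matched [3+2] sum.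
3. Helper: the unstable ketene is replaced by the stable 1-alkoxyallene (CH2 in place of O). The CH2 is removed by ozonolysis before the ozone-sensitive diene is attached.
4. Forward order: purchased pyridine ring, keto ester by directed lithiation, boronate, Rh-catalysed annulation that closes the carbocycle, ozonolysis, side chain joined last.
5. Stereochemistry: C5 and C6 arise together in the annulation (chiral bisphosphine on Rh for C5; allyl geometry and a closed transition state for C6 relative to C5). C5′ comes from (S)-2-methylbutan-1-ol, and both E alkenes come from Wittig and boron–Wittig olefinations.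

Key step: step 4

Numbering: C1, N2, C3 (dienyl), C4, C4a, C5 (carbinol), C6 (methoxy carbon), C7 (ketone) and C7a follow the cyclopenta[c]pyridine skeleton. Primed numbers belong to the side chain.
Assumption: the sense of asymmetric induction in step 4 cannot be derived from a close model. (R)-BINAP is written, and the equally available (S)-ligand takes its place if the mirror-image core should prevail.

**Step 1**
Reactants: 1 5-bromo-2-chloropyridine; 2 dimethyl oxalate
Product: 4 methyl 2-(5-bromo-2-chloropyridin-4-yl)-2-oxoacetate, via 5-bromo-2-chloro-4-lithiopyridine 3 (not isolated)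
Conditions: LDA (commercial solution, 1.05 equiv), THF, −78 °C; cannulation into 2 (3 equiv), THF, −78 °C; AcOH quench at −78 °C
Reagents that add atoms: none
Why: Directed ortho-lithiation removes H-4 (next to bromine, γ to nitrogen), and inverse addition of the aryllithium to excess oxalate stops at the tetrahedral adduct, which should release the α-keto ester on acidic quench (acylation of an aryllithium with a dialkyl oxalate).

**Step 2**
Reactants: 4 methyl 2-(5-bromo-2-chloropyridin-4-yl)-2-oxoacetate
Product: 5 methyl 2-[2-chloro-5-(4,4,5,5-tetramethyl-1,3,2-dioxaborolan-2-yl)pyridin-4-yl]-2-oxoacetate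
Conditions: B2pin2, Pd(dppf)Cl2 (5 mol %), KOAc, 1,4-dioxane, 85 °C
Reagents that add atoms: bis(pinacolato)diboron, CC1(C)OB(OC1(C)C)B1OC(C)(C)C(C)(C)O1
Why: In this Miyaura borylation, Pd(0)/dppf inserts into C–Br much faster than into C–Cl, and the weak base KOAc should leave the keto ester untouched.

**Step 3**
Reactants: 6 methoxyallene (1-methoxypropa-1,2-diene)
Product: 8 3-methoxybuta-1,2-diene, via 1-lithio-1-methoxyallene 7 (not isolated)
Conditions: n-BuLi, Et2O, −40 °C; MeI, −40 °C to rt; distillation
Reagents that add atoms: iodomethane, CI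
Why: This is α-lithiation and alkylation of an alkoxyallene, in which the proton on the oxygen-bearing allene carbon is the most acidic one and the lithioallene is methylated at that carbon.

**Step 4**
Reactants: 5 methyl 2-[2-chloro-5-(4,4,5,5-tetramethyl-1,3,2-dioxaborolan-2-yl)pyridin-4-yl]-2-oxoacetate; 8 3-methoxybuta-1,2-diene
Product: 10 methyl (5R,6R)-3-chloro-5-hydroxy-6-methoxy-6-methyl-7-methylidene-6,7-dihydro-5H-cyclopenta[c]pyridine-5-carboxylate, via allylrhodium species 9 (not isolated)
Conditions: [RhCl(C2H4)2]2 (2.5 mol %), (R)-BINAP (5.5 mol %), KOMe (10 mol %), 8 (3 equiv), 1,4-dioxane/MeOH 10:1, 50 °C, sealed tube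
Reagents that add atoms: none
Why: Proposed new method: Boron-to-rhodium transmetalation gives a pyridin-3-yl–Rh(I) species held by the neighbouring ketone oxygen, this carborhodates the unsubstituted C=CH2 bond of 8 with aryl delivery to the central allene carbon (C7a–C7 bond) to give allylrhodium 9, 9 adds through its oxygen-bearing terminus to the α-keto ester carbon (C5–C6 bond), and methanolysis of the rhodium alkoxide returns Rh–OMe. The closest known reaction types are the Rh(I)-catalysed [3+2] annulations of ortho-acylarylboron reagents with alkynes and of aryl ketimines with allenes and the arylative cyclisation of allenyl ketones; what has not been shown is a 1-alkoxyallene as ketene surrogate together with an α-keto ester acceptor that builds two adjacent fully substituted carbons. The only ring formed, the carbocycle C4a–C5–C6–C7–C7a, closes 5-exo-trig on the C5=O bond, with the C6–C7 part of the allyl unit inside the ring and rhodium bridging the CH2 terminus and the ketone oxygen (syn-SE2′ delivery). C5 is controlled by the C2-symmetric bisphosphine on this bridging rhodium, which leaves one face of the bound keto ester open. C6 is controlled relative to C5: aryl delivery from the allene flank that bears the smaller, rhodium-coordinating methoxy group gives the (E)-allyl form (OMe cis to pyridyl), and its closed transition state puts OMe anti to the C5–O bond and beside CO2Me and the methyl group anti to CO2Me, which is also the arrangement with the least eclipsing between the two new quaternary carbons. The step needs C–B over C–Cl chemoselectivity (Rh(I) does not insert into the chloropyridine), attack by the substituted allyl terminus and not by CH2 (the normal γ-selectivity of a primary σ-allyl metal), and ring closure faster than protonation of 9 or intermolecular arylation of the keto ester, which the ortho position of the acceptor and an excess of 8 should secure.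

**Step 5**
Reactants: 10 methyl (5R,6R)-3-chloro-5-hydroxy-6-methoxy-6-methyl-7-methylidene-6,7-dihydro-5H-cyclopenta[c]pyridine-5-carboxylate
Product: 12 methyl (5R,6S)-3-chloro-5-hydroxy-6-methoxy-6-methyl-7-oxo-6,7-dihydro-5H-cyclopenta[c]pyridine-5-carboxylate, via spiro secondary ozonide 11 (not isolated)
Conditions: O3, CH2Cl2, −78 °C; Me2S, −78 °C to rt
Reagents that add atoms: ozone, [O-][O+]=O
Why: In this ozonolysis with reductive work-up, the exocyclic 1,1-disubstituted alkene is the only C=C bond present and the electron-poor chloropyridine is inert to ozone at −78 °C, so the CH2 helper should leave as formaldehyde without touching C5 or C6 (the C6 descriptor changes only because the CIP ranking changes).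

**Step 6**
Reactants: 13 (S)-2-methylbutan-1-ol
Product: 14 (S)-2-methylbutanal
Conditions: TEMPO (1 mol %), KBr (10 mol %), aq NaOCl (pH 9.5, NaHCO3), CH2Cl2, 0 °C
Reagents that add atoms: none
Why: The Anelli-type TEMPO/hypochlorite oxidation runs at 0 °C in a buffered two-phase medium and is established for α-branched aldehydes without loss of configuration.

**Step 7**
Reactants: 14 (S)-2-methylbutanal; 15 2-(triphenyl-λ5-phosphanylidene)propanal
Product: 16 (2E,4S)-2,4-dimethylhex-2-enal
Conditions: PhMe, 90 °C, sealed tube
Reagents that add atoms: none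
Why: Wittig olefination with a stabilised formyl ylide should give the (E)-trisubstituted enal, and the weakly basic ylide should not enolise the α-stereocentre.

**Step 8**
Reactants: 16 (2E,4S)-2,4-dimethylhex-2-enal; 17 bis(4,4,5,5-tetramethyl-1,3,2-dioxaborolan-2-yl)methane
Product: 19 2-[(1E,3E,5S)-3,5-dimethylhepta-1,3-dien-1-yl]-4,4,5,5-tetramethyl-1,3,2-dioxaborolane, via lithiated diborylmethane 18 (not isolated)
Conditions: 2,2,6,6-tetramethylpiperidine, n-BuLi, THF, 0 °C; 17, 0 °C; 16, −78 °C to rt
Reagents that add atoms: none
Why: In this boron–Wittig olefination, the lithiated gem-diborylmethane adds 1,2 to the hindered enal, and syn B–O elimination from the less crowded adduct should give the (E)-alkenyl boronate.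

**Step 9**
Reactants: 12 methyl (5R,6S)-3-chloro-5-hydroxy-6-methoxy-6-methyl-7-oxo-6,7-dihydro-5H-cyclopenta[c]pyridine-5-carboxylate; 19 2-[(1E,3E,5S)-3,5-dimethylhepta-1,3-dien-1-yl]-4,4,5,5-tetramethyl-1,3,2-dioxaborolane
Product: 20 methyl (5R,6S)-3-[(1E,3E,5S)-3,5-dimethylhepta-1,3-dien-1-yl]-5-hydroxy-6-methoxy-6-methyl-7-oxo-6,7-dihydro-5H-cyclopenta[c]pyridine-5-carboxylate (target)
Conditions: XPhos Pd G3 (3 mol %), K3PO4 (0.5 M aq, 2 equiv), THF, 40 °C
Reagents that add atoms: none
Why: In this Suzuki–Miyaura coupling, the C3–Cl bond is activated by the adjacent ring nitrogen and by the acyl group on the para carbon C7a, so a bulky biarylphosphine catalyst should couple it at 40 °C with retention of the diene geometry and with the aldol unit left closed.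

**Compound list**
1 | 5-bromo-2-chloropyridine | Clc1ccc(Br)cn1 | starting material
2 | dimethyl oxalate | COC(=O)C(=O)OC | starting material
3 | 5-bromo-2-chloro-4-lithiopyridine | [Li]c1cc(Cl)ncc1Br | intermediate
4 | methyl 2-(5-bromo-2-chloropyridin-4-yl)-2-oxoacetate | COC(=O)C(=O)c1cc(Cl)ncc1Br | intermediate
5 | methyl 2-[2-chloro-5-(4,4,5,5-tetramethyl-1,3,2-dioxaborolan-2-yl)pyridin-4-yl]-2-oxoacetate | COC(=O)C(=O)c1cc(Cl)ncc1B1OC(C)(C)C(C)(C)O1 | intermediate
6 | methoxyallene (1-methoxypropa-1,2-diene) | COC=C=C | starting material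
7 | 1-lithio-1-methoxyallene | [Li]C(OC)=C=C | intermediate
8 | 3-methoxybuta-1,2-diene | COC(C)=C=C | intermediate
9 | (E)-σ-allylrhodium species, methyl 2-{2-chloro-5-[3-methoxy-1-rhodiobut-2-en-2-yl]pyridin-4-yl}-2-oxoacetate (bisphosphine on Rh omitted) | COC(=O)C(=O)c1cc(Cl)ncc1/C(C[Rh])=C(/C)OC | intermediate
10 | methyl (5R,6R)-3-chloro-5-hydroxy-6-methoxy-6-methyl-7-methylidene-6,7-dihydro-5H-cyclopenta[c]pyridine-5-carboxylate | Clc1cc2c(cn1)C(=C)[C@@](C)(OC)[C@@]2(O)C(=O)OC | intermediate
11 | spiro secondary ozonide (1,2,4-trioxolane at C7) of 10, C7 configuration undefined | Clc1cc2c(cn1)C1(OCOO1)[C@@](C)(OC)[C@@]2(O)C(=O)OC | intermediate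
12 | methyl (5R,6S)-3-chloro-5-hydroxy-6-methoxy-6-methyl-7-oxo-6,7-dihydro-5H-cyclopenta[c]pyridine-5-carboxylate | Clc1cc2c(cn1)C(=O)[C@@](C)(OC)[C@@]2(O)C(=O)OC | intermediate
13 | (S)-2-methylbutan-1-ol | CC[C@H](C)CO | starting material
14 | (S)-2-methylbutanal | CC[C@H](C)C=O | intermediate
15 | 2-(triphenyl-λ5-phosphanylidene)propanal | CC(C=O)=P(c1ccccc1)(c1ccccc1)c1ccccc1 | starting material
16 | (2E,4S)-2,4-dimethylhex-2-enal | CC[C@H](C)/C=C(C)/C=O | intermediate
17 | bis(4,4,5,5-tetramethyl-1,3,2-dioxaborolan-2-yl)methane | CC1(C)OB(CB2OC(C)(C)C(C)(C)O2)OC1(C)C | starting material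
18 | lithio-bis(4,4,5,5-tetramethyl-1,3,2-dioxaborolan-2-yl)methane | [Li]C(B1OC(C)(C)C(C)(C)O1)B1OC(C)(C)C(C)(C)O1 | intermediate
19 | 2-[(1E,3E,5S)-3,5-dimethylhepta-1,3-dien-1-yl]-4,4,5,5-tetramethyl-1,3,2-dioxaborolane | CC[C@H](C)/C=C(C)/C=C/B1OC(C)(C)C(C)(C)O1 | intermediate
20 | methyl (5R,6S)-3-[(1E,3E,5S)-3,5-dimethylhepta-1,3-dien-1-yl]-5-hydroxy-6-methoxy-6-methyl-7-oxo-6,7-dihydro-5H-cyclopenta[c]pyridine-5-carboxylate | CC[C@H](C)/C=C(C)/C=C/c1cc2c(cn1)C(=O)[C@@](C)(OC)[C@@]2(O)C(=O)OC | target

**Step count**
Total step count: 9. Longest linear sequence: 5 steps (steps 1, 2, 4, 5, 9) from 5-bromo-2-chloropyridine.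

**Steps most likely to fail**

1. Step 4 (Proposed new method).
 - What may go wrong: protonation or β-hydride loss of the allylrhodium species before ring closure, closure through the CH2 terminus, intermolecular arylation of the keto ester, or poor facial selectivity at C5 or C6.
 - Fallback: known reactions make the two bonds one after the other, setting out from bromide 4 and allene 8. A copper(I)-catalysed enantioselective borylative allene–ketone coupling (CuCl, chiral bisphosphine, NaOt-Bu, B2pin2, THF) adds B–Cu across the allene. The 2-borylallylcopper then attacks the keto ester through its substituted terminus in a chair-like transition state. This should give methyl (2R,3R)-2-(5-bromo-2-chloropyridin-4-yl)-2-hydroxy-3-methoxy-3-methyl-4-(4,4,5,5-tetramethyl-1,3,2-dioxaborolan-2-yl)pent-4-enoate F1. An intramolecular Suzuki–Miyaura coupling of its alkenyl boronate with the C–Br bond (Pd(dppf)Cl2, K3PO4, dioxane/water) then closes C7–C7a, and the route is rejoined at 10.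

2. Step 9.
 - What may go wrong: base-induced retro-aldol opening of the C5–C6 bond and reclosure, which would erase both ring stereocentres, or saponification of the methyl ester.
 - Fallback: a protecting-group detour from 12. TESOTf and 2,6-lutidine (CH2Cl2, 0 °C) should give methyl (5R,6S)-3-chloro-6-methoxy-6-methyl-7-oxo-5-(triethylsilyloxy)-6,7-dihydro-5H-cyclopenta[c]pyridine-5-carboxylate F2, which can no longer open by retro-aldol. Suzuki–Miyaura coupling of it with 19 should give methyl (5R,6S)-3-[(1E,3E,5S)-3,5-dimethylhepta-1,3-dien-1-yl]-6-methoxy-6-methyl-7-oxo-5-(triethylsilyloxy)-6,7-dihydro-5H-cyclopenta[c]pyridine-5-carboxylate F3. HF·pyridine (THF, 0 °C) removes the silyl group, and the route is rejoined at 20.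

3. Step 2.
 - What may go wrong: protodeboronation of the electron-poor ortho-acyl pyridyl boronate, hydrodebromination, or attack of the borylating medium on the keto ester.
 - Fallback: a different organometallic handle made under base-free conditions, setting out from 4. Palladium-catalysed stannylation with hexamethylditin (Pd(PPh3)4, toluene, 100 °C) should give methyl 2-[2-chloro-5-(trimethylstannyl)pyridin-4-yl]-2-oxoacetate F4. Tin-to-rhodium transmetalation is known for aryl stannanes, so this compound enters the annulation with 8 in place of 5, and the route is rejoined at 10.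

**Further compounds**
F1 | step 4 | methyl (2R,3R)-2-(5-bromo-2-chloropyridin-4-yl)-2-hydroxy-3-methoxy-3-methyl-4-(4,4,5,5-tetramethyl-1,3,2-dioxaborolan-2-yl)pent-4-enoate | C=C(B1OC(C)(C)C(C)(C)O1)[C@@](C)(OC)[C@@](c1cc(Cl)ncc1Br)(O)C(=O)OC
F2 | step 9 | methyl (5R,6S)-3-chloro-6-methoxy-6-methyl-7-oxo-5-(triethylsilyloxy)-6,7-dihydro-5H-cyclopenta[c]pyridine-5-carboxylate | Clc1cc2c(cn1)C(=O)[C@@](C)(OC)[C@@]2(O[Si](CC)(CC)CC)C(=O)OC
F3 | step 9 | methyl (5R,6S)-3-[(1E,3E,5S)-3,5-dimethylhepta-1,3-dien-1-yl]-6-methoxy-6-methyl-7-oxo-5-(triethylsilyloxy)-6,7-dihydro-5H-cyclopenta[c]pyridine-5-carboxylate | CC[C@H](C)/C=C(C)/C=C/c1cc2c(cn1)C(=O)[C@@](C)(OC)[C@@]2(O[Si](CC)(CC)CC)C(=O)OC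
F4 | step 2 | methyl 2-[2-chloro-5-(trimethylstannyl)pyridin-4-yl]-2-oxoacetate | COC(=O)C(=O)c1cc(Cl)ncc1[Sn](C)(C)C
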